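A small charge of protic impurity, 0.250 M, stands against 0.50 M of solid substrate in the flask, and the runs point to a loss taken one for one. If so, the two rates of loss are equal at every moment, time drops out of their ratio, and two amounts remain: the impurity charge $c_H$ and the solid charge $c_S$. The impurity is then the limiting reagent of the loss, and the remainder $C = 1 - c_H/c_S$, the share of the solid charge left over once the impurity is spent one for one, is 50.0 % here.

| setting | larch | cedar | alder | flask |
|---|---|---|---|---|
| solid substrate | 0.50 M | 0.50 M | 0.50 M | 0.50 M |
| solid reagent | 0.53 equiv | 2.1 equiv | 1.05 equiv | 1.05 equiv |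
| protic impurity | 0.25 M | 0.25 M | 0.50 M | 0.250 M |
| remark | run made earlier | run made earlier | run made earlier |  |
| time |  |  |  | 50 min |

| run | time / min | product / % | dissolved substrate / % |
|---|---|---|---|
| larch | 5.00 | 2.8 | 14.3 |
| larch | 10.0 | 7.6 | 24.7 |
| larch | 15.0 | 9.9 | 28.8 |
| larch | 30.0 | 27.5 | 25.8 |
| larch | 60.0 | 35.6 | 13.9 |
| cedar | 5.00 | 3.9 | 14.4 |
| cedar | 15.0 | 16.7 | 26.1 |
| cedar | 30.0 | 41.0 | 8.4 |
| cedar | 40.0 | 46.9 | 3.0 |
| cedar | 60.0 | 50.1 | 0.3 |
| alder | 5.00 | 2.8 | 14.9 |
| alder | 10.0 | 9.0 | 9.9 |
| alder | 15.0 | 13.7 | 7.4 |
| alder | 30.0 | 15.3 | 1.8 |
| alder | 60.0 | 16.9 | 0 |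

(standard deviation of a reading: 1 percentage point)

- as a solid, counted per litre of solution: solid substrate, solid reagent
- what was read earlier has a scatter of 1 percentage point, one standard deviation
- at the start none of the solid substrate is in solution
- at the start none of the solid reagent is in solution
- dissolved substrate means what is dissolved; the solid is not counted in it

- how much product there is at 50 min, in percent of the solid substrate charged
- concentration of dissolved substrate in solution at 50 min, in percent of saturation

In the cedar run, product plus dissolved substrate reads 50.4 % at 60.0 min, against a remainder of 50.0 %. In the alder run, with impurity equal to the solid charge, the product reads 16.9 % where the remainder is 0 %, so the rule is used here only with the impurity the smaller charge. This reckoning therefore expects the flask's product to stand below 50.0 % by what is still dissolved at 50 min.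

The forecast gives 46 % and 9 %, holding that “the impurity destroys solid substrate roughly 1:1”.

The flask gives 46.4 % and 4.86 %.

    solid substrate ⇌ dissolved substrate, rate k1*(cs1 - [dissolved substrate]) while solid is left; crystals form when [dissolved substrate] > cs1 (solubility = 0.380 M, k = 7.94 × 10⁻⁴ /s)
    dissolved substrate + partner → product (k = 0.00305 /M/s)
    solid reagent ⇌ partner, rate k3*(cs3 - [partner]) while solid is left; crystals form when [partner] > cs3 (solubility = 0.460 M, k = 0.0182 /s)
    solid substrate + protic impurity → quenched substrate (k = 0.0488 /M/s)

At 50.0 min, quenched substrate stands at 49.9 % of the solid charged, with 0.11 % of the impurity left. The remainder less the product leaves 3.60 %, and the dissolved substrate present is 3.70 %.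

With 0.15 M of impurity, a neighbour flask has a remainder of 70.0 %. It gives 60.3 % product and 9.65 % dissolved substrate at 50.0 min, together 70.0 %.

(The readings stem from a simulated flask with made-up constants, and the scatter is random.)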